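**Retrosynthetic overview**

1. Target 19 is methyl 6α-angeloyloxy-1β,4α,8α-trihydroxy-5αH-eudesm-11(13)-en-12-oate. The methyl ester/8-OH pair is unmasked late from an 8,12-lactone, and the 1β-OH comes last by reduction of a C1 ketone.
2. Key disconnection: ring B is cut at C6–C7 and C9–C10. This is a [3+3] union of the ring A enone-aldehyde 5 (C6 = CHO on C5; C10 = β-carbon of a C4 enone) with the bis-iodide butenolide 8 (C7–C8–C9 plus C11, C12, C13 and O8).
3. Enabling feature: the triad C6(O)–C7(C11=C13, C12=O)–C8(O) of ring B is a masked β-(hydroxyalkyl)-α-methylene-γ-butyrolactone, the retron of a 2-carbonylallyl metal adding through C7 to a C6 aldehyde. C10 lies β to C4 (held as a ketone) through C5, so a C9 radical on the same fragment can close ring B by conjugate addition.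
4. Ring order: ring A (from an arene, achiral) and the lactone ring (chiral pool; C8 is the only stereocentre brought in) come first, and ring B forms in the key step. Then C4=O becomes C4(CH3)OH, O6 is angeloylated, and the C1 ketal and the lactone are unmasked.

Key step: step 7

Remark: decalins carry eudesmane numbering (ring A = C1–C5 and C10, ring B = C5–C10, C11 on C7 bears C12 and C13, C14 on C10, C15 on C4; β = face of the C10 methyl group; angeloyl = (Z)-2-methylbut-2-enoyl), and (R)-5-(hydroxymethyl)furan-2(5H)-one 6 is assumed to be purchasable as a chiral-pool butenolide.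

**Route**

Step 1
Reactants: 1 4-methoxy-3-methylphenol
Product: 2 4,4-dimethoxy-3-methylcyclohexa-2,5-dien-1-one
Conditions: PhI(OAc)2, MeOH, 0 °C
Reagents that add atoms: methanol CO
Why: Oxidative dearomatisation of a para-alkoxyphenol in methanol should give the quinone monoketal, which fixes the para C1/C4 dioxygenation of ring A (no stereocentre).

Step 2
Reactants: 2 4,4-dimethoxy-3-methylcyclohexa-2,5-dien-1-one
Product: 3 4,4-dimethoxy-3-methylcyclohex-2-en-1-one
Conditions: H2 (1 atm), RhCl(PPh3)3 (cat.), benzene, rt
Reagents that add atoms: none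
Why: Homogeneous hydrogenation should saturate the unhindered disubstituted C=C and leave the trisubstituted β-methyl enone C=C next to the quaternary ketal carbon.

Step 3
Reactants: 3 4,4-dimethoxy-3-methylcyclohex-2-en-1-one
Product: 4 2-iodo-4,4-dimethoxy-3-methylcyclohex-2-en-1-one
Conditions: I2, pyridine, CH2Cl2, 0 °C to rt
Reagents that add atoms: iodine II
Why: Iodine–pyridine α-iodination of a cyclic enone (conjugate addition of pyridine, iodination, elimination) places the halogen on the future C5.

Step 4
Reactants: 4 2-iodo-4,4-dimethoxy-3-methylcyclohex-2-en-1-one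
Product: 5 3,3-dimethoxy-2-methyl-6-oxocyclohex-1-ene-1-carbaldehyde
Conditions: CO (1 atm), Bu3SnH (syringe pump), Pd(PPh3)4 (cat.), toluene, 50 °C
Reagents that add atoms: carbon monoxide [C-]#[O+]
Why: Palladium-catalysed reductive carbonylation (formylation) of the vinyl iodide installs C6 as the aldehyde; slow addition of the tin hydride should limit conjugate reduction of the product.

Step 5
Reactants: 6 (R)-5-(hydroxymethyl)furan-2(5H)-one
Product: 7 (R)-3,5-bis(hydroxymethyl)furan-2(5H)-one
Conditions: aq. HCHO (37 %), imidazole, THF/H2O, rt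
Reagents that add atoms: formaldehyde C=O
Why: Morita–Baylis–Hillman α-hydroxymethylation of the unsaturated lactone attaches C13 to C11 under weakly basic conditions that should leave the stereocentre (future C8) untouched.

Step 6
Reactants: 7 (R)-3,5-bis(hydroxymethyl)furan-2(5H)-one
Product: 8 (R)-3,5-bis(iodomethyl)furan-2(5H)-one
Conditions: I2, PPh3, imidazole, CH2Cl2, 0 °C, dark
Reagents that add atoms: iodine II
Why: Appel-type iodination converts both primary alcohols into iodides (allylic C13–I and alkyl C9–I) without touching the stereocentre.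

Step 7
Reactants: 5 3,3-dimethoxy-2-methyl-6-oxocyclohex-1-ene-1-carbaldehyde and 8 (R)-3,5-bis(iodomethyl)furan-2(5H)-one
Product: 11 6α-hydroxy-1,1-dimethoxy-4-oxo-15-nor-5αH-eudesm-11(13)-en-12,8α-olide, via allylzinc iodide 9 (not isolated), via Barbier adduct 10 (not isolated)
Conditions: Zn dust, CuI (0.3 equiv), THF/H2O 4:1, ultrasound, 0 °C to rt
Reagents that add atoms: none
Why: Proposed new method: one zinc–copper couple in wet THF is asked to perform two reductions in sequence, the zinc Barbier allylation of an aldehyde by a 3-(halomethyl)butenolide and the zinc/CuI (Luche-type) radical conjugate addition of an alkyl iodide to an enone, which are the closest known reaction types and have not been run as one tandem. The allylic C13–I bond of 8 is reduced first to allylzinc 9, which adds through its γ-carbon C7 to the aldehyde carbon C6 of 5 in a closed six-membered chair transition state; because the butenolide ring holds C8 trans to C13, C8 is equatorial in that chair and the 6,7-anti adduct 10 results, and because the aldehyde approaches C7 anti to the CH2I group on C8, H7 and H8 end up trans. Electron transfer to the primary C9–I bond of 10 then gives a nucleophilic alkyl radical that closes ring B by a 6-endo-trig cyclisation onto C10, the β-carbon of the C4 enone, through a chair in which O6, C11 and O8 are all equatorial (enforced by the trans-fused lactone), so that C9 enters C10 from the α face and the C10 methyl group ends up β, on the face of H6 and H8. The resulting α-keto radical at C5 is reduced to the zinc enolate and protonated from the α face to give the trans-decalin, which is also the thermodynamic epimer because C5 stays enolisable next to the C4 ketone. The step needs 1,2-addition to the aldehyde before any reaction at the enone, and reduction of the allylic iodide before the alkyl iodide and before 5 itself; the high reactivity of aldehydes toward allylzinc reagents, the shielding of the tetrasubstituted C5=C10 bond and the far easier reduction of an allylic C–I bond should secure this order, and 6-endo closure is favoured over 5-exo attack at C5 because only attack at C10 gives a stabilised radical.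

Step 8
Reactants: 11 6α-hydroxy-1,1-dimethoxy-4-oxo-15-nor-5αH-eudesm-11(13)-en-12,8α-olide
Product: 12 6α-hydroxy-1,1-dimethoxy-5αH-eudesma-4(15),11(13)-dien-12,8α-olide
Conditions: Zn, CH2Br2, TiCl4 (pre-formed reagent), THF/CH2Cl2, 0 °C to rt
Reagents that add atoms: dibromomethane BrCBr
Why: Takai–Lombardo methylenation: the non-basic zinc–titanium methylene reagent should olefinate the hindered, enolisable C4 ketone without retro-aldol cleavage of the β-hydroxy ketone or epimerisation at C5, and it prefers the ketone to the lactone carbonyl.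

Step 9
Reactants: 12 6α-hydroxy-1,1-dimethoxy-5αH-eudesma-4(15),11(13)-dien-12,8α-olide
Product: 14 4α,6α-dihydroxy-1,1-dimethoxy-5αH-eudesm-11(13)-en-12,8α-olide, via organomercurial 13 (not isolated)
Conditions: Hg(OAc)2, THF/H2O 1:1, rt; then Bu3SnH, THF, 0 °C
Reagents that add atoms: water O
Why: Markovnikov oxymercuration–demercuration of the electron-rich C4=C15 bond (the electron-poor α-methylene lactone is inert); water should attack C4 from the equatorial α face because the axial β face is blocked by the syn-axial C10 methyl group, setting 4α-OH/4β-CH3, and tin hydride is used for demercuration because borohydride would reduce the α-methylene lactone.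

Step 10
Reactants: 14 4α,6α-dihydroxy-1,1-dimethoxy-5αH-eudesm-11(13)-en-12,8α-olide
Product: 15 6α-angeloyloxy-4α-hydroxy-1,1-dimethoxy-5αH-eudesm-11(13)-en-12,8α-olide
Conditions: angelic acid, 2,4,6-trichlorobenzoyl chloride, Et3N, toluene, rt; then 14, toluene, 80 °C
Reagents that add atoms: angelic acid C/C=C(/C)C(=O)O
Why: Yamaguchi-type esterification through the mixed anhydride acylates the only secondary hydroxyl (6α-OH; the tertiary 4-OH is inert) and is run without DMAP to keep the Z-configured angeloyl group from isomerising.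

Step 11
Reactants: 15 6α-angeloyloxy-4α-hydroxy-1,1-dimethoxy-5αH-eudesm-11(13)-en-12,8α-olide
Product: 16 6α-angeloyloxy-4α-hydroxy-1-oxo-5αH-eudesm-11(13)-en-12,8α-olide
Conditions: pyridinium p-toluenesulfonate (cat.), acetone/H2O 4:1, 45 °C
Reagents that add atoms: water O
Why: Acid-catalysed hydrolysis of the dimethyl ketal unmasks the C1 ketone; the buffered acid should be too mild to dehydrate the tertiary alcohol or isomerise the angelate.

Step 12
Reactants: 16 6α-angeloyloxy-4α-hydroxy-1-oxo-5αH-eudesm-11(13)-en-12,8α-olide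
Product: 18 methyl 6α-angeloyloxy-4α,8α-dihydroxy-1-oxo-5αH-eudesm-11(13)-en-12-oate, via lithium carboxylate 17 (not isolated)
Conditions: LiOH·H2O (1.05 equiv), THF/H2O, 0 °C; evaporation; then MeI, DMF, 0 °C to rt
Reagents that add atoms: lithium hydroxide [Li+].[OH-]; iodomethane CI
Why: Saponification of the strained trans-fused α-methylene-γ-lactone by one equivalent of hydroxide is expected to be much faster than attack on the hindered angelate, and alkylative esterification of the carboxylate with MeI fixes the open form as the methyl ester before relactonisation; no stereocentre is touched.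

Step 13
Reactants: 18 methyl 6α-angeloyloxy-4α,8α-dihydroxy-1-oxo-5αH-eudesm-11(13)-en-12-oate
Product: 19 methyl 6α-angeloyloxy-1β,4α,8α-trihydroxy-5αH-eudesm-11(13)-en-12-oate (target)
Conditions: NaBH4, CeCl3·7H2O, MeOH, −78 °C
Reagents that add atoms: none
Why: Luche reduction: the cerium-modified borohydride should add 1,2 to the C1 ketone from the α face (axial attack; the β face is shielded by the angular C10 methyl group) to give the equatorial 1β-alcohol, sparing the acrylate and the angelate.

**Compound list**

1 | 4-methoxy-3-methylphenol | COc1ccc(O)cc1C | starting material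
2 | 4,4-dimethoxy-3-methylcyclohexa-2,5-dien-1-one | COC1(OC)C=CC(=O)C=C1C | intermediate
3 | 4,4-dimethoxy-3-methylcyclohex-2-en-1-one | COC1(OC)CCC(=O)C=C1C | intermediate
4 | 2-iodo-4,4-dimethoxy-3-methylcyclohex-2-en-1-one | COC1(OC)CCC(=O)C(I)=C1C | intermediate
5 | 3,3-dimethoxy-2-methyl-6-oxocyclohex-1-ene-1-carbaldehyde (ring A fragment; CHO carbon = C6) | COC1(OC)CCC(=O)C(C=O)=C1C | intermediate
6 | (R)-5-(hydroxymethyl)furan-2(5H)-one | O=C1O[C@@H](CO)C=C1 | starting material
7 | (R)-3,5-bis(hydroxymethyl)furan-2(5H)-one | O=C1O[C@@H](CO)C=C1CO | intermediate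
8 | (R)-3,5-bis(iodomethyl)furan-2(5H)-one | O=C1O[C@@H](CI)C=C1CI | intermediate
9 | allylzinc iodide, [(5R)-5-(iodomethyl)-2-oxo-2,5-dihydrofuran-3-yl]methylzinc iodide (forms in the flask) | O=C1O[C@@H](CI)C=C1C[Zn]I | intermediate
10 | Barbier adduct, (4S,5R)-4-[(S)-(3,3-dimethoxy-2-methyl-6-oxocyclohex-1-en-1-yl)(hydroxy)methyl]-5-(iodomethyl)-3-methylideneoxolan-2-one (forms in the flask) | C=C1C(=O)O[C@@H](CI)[C@@H]1[C@H](O)C1=C(C)C(OC)(OC)CCC1=O | intermediate
11 | 6α-hydroxy-1,1-dimethoxy-4-oxo-15-nor-5αH-eudesm-11(13)-en-12,8α-olide (7αH; 8βH; 10β-CH3; trans-decalin; trans-fused lactone) | C=C(C3=O)[C@H]1[C@H](O)[C@@H]2[C@@](C)(C[C@@H]1O3)C(OC)(OC)CCC2=O | intermediate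
12 | 6α-hydroxy-1,1-dimethoxy-5αH-eudesma-4(15),11(13)-dien-12,8α-olide | C=C(C3=O)[C@H]1[C@H](O)[C@@H]2[C@@](C)(C[C@@H]1O3)C(OC)(OC)CCC2=C | intermediate
13 | organomercurial, 15-(acetoxymercurio)-4α,6α-dihydroxy-1,1-dimethoxy-5αH-eudesm-11(13)-en-12,8α-olide (forms in the flask) | C=C(C3=O)[C@H]1[C@H](O)[C@@H]2[C@@](C)(C[C@@H]1O3)C(OC)(OC)CC[C@@]2(C[Hg]OC(C)=O)O | intermediate
14 | 4α,6α-dihydroxy-1,1-dimethoxy-5αH-eudesm-11(13)-en-12,8α-olide (4β-CH3) | C=C(C3=O)[C@H]1[C@H](O)[C@@H]2[C@@](C)(C[C@@H]1O3)C(OC)(OC)CC[C@@]2(C)O | intermediate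
15 | 6α-angeloyloxy-4α-hydroxy-1,1-dimethoxy-5αH-eudesm-11(13)-en-12,8α-olide | C=C(C3=O)[C@H]1[C@H](OC(=O)/C(C)=C\C)[C@@H]2[C@@](C)(C[C@@H]1O3)C(OC)(OC)CC[C@@]2(C)O | intermediate
16 | 6α-angeloyloxy-4α-hydroxy-1-oxo-5αH-eudesm-11(13)-en-12,8α-olide | C=C(C3=O)[C@H]1[C@H](OC(=O)/C(C)=C\C)[C@@H]2[C@@](C)(C[C@@H]1O3)C(=O)CC[C@@]2(C)O | intermediate
17 | lithium carboxylate, lithium 6α-angeloyloxy-4α,8α-dihydroxy-1-oxo-5αH-eudesm-11(13)-en-12-oate (forms in the flask) | C=C(C(=O)[O-])[C@H]1[C@H](OC(=O)/C(C)=C\C)[C@@H]2[C@@](C)(C[C@@H]1O)C(=O)CC[C@@]2(C)O.[Li+] | intermediate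
18 | methyl 6α-angeloyloxy-4α,8α-dihydroxy-1-oxo-5αH-eudesm-11(13)-en-12-oate | C=C(C(=O)OC)[C@H]1[C@H](OC(=O)/C(C)=C\C)[C@@H]2[C@@](C)(C[C@@H]1O)C(=O)CC[C@@]2(C)O | intermediate
19 | methyl 6α-angeloyloxy-1β,4α,8α-trihydroxy-5αH-eudesm-11(13)-en-12-oate (1R,4R,5S,6S,7R,8S,10R) | C=C(C(=O)OC)[C@H]1[C@H](OC(=O)/C(C)=C\C)[C@@H]2[C@@](C)(C[C@@H]1O)[C@H](O)CC[C@@]2(C)O | target

**Count and risks**

Total step count: 13. Longest linear sequence: 11 steps (steps 1–4, then 7–13).

Steps most likely to fail:

1. Step 7 (the proposed tandem). Zinc may reduce the doubly activated alkene of 5 or cleave its allylic ketal before the allylzinc has formed. The allylzinc may be protonated or may dimerise. The C9 radical may be reduced before it cyclises, and the O6 zinc alkoxide may translactonise onto C12. The fallback separates the two events with known chemistry. It sets out from 5 and 8: indium powder in THF/H2O (indium Barbier allylation, which leaves enones and alkyl iodides alone) would give the isolated Barbier adduct 10. A tin hydride chain reaction (Bu3SnH, AIBN, benzene, 80 °C, syringe pump) would then effect the 6-endo-trig radical cyclisation of 10, with equilibration at C5 on silica or with a trace of base. The fallback rejoins the route at 11 and needs no compound outside the list.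

2. Step 12. Hydroxide may attack the angelate as well as the lactone, the O8 alkoxide may pull the angeloyl group over from O6, or the hydroxy acid may relactonise before O-methylation. The fallback opens the lactone before the angelate is present and differentiates the two secondary hydroxyls by silylation. It sets out from 14: LiOH in THF/H2O then MeI in DMF would give methyl 4α,6α,8α-trihydroxy-1,1-dimethoxy-5αH-eudesm-11(13)-en-12-oate F1. Et3SiCl and imidazole at −20 °C should silylate the least hindered 8-OH to give methyl 4α,6α-dihydroxy-1,1-dimethoxy-8α-(triethylsilyloxy)-5αH-eudesm-11(13)-en-12-oate F2. Mixed-anhydride angeloylation as in step 10 would give methyl 6α-angeloyloxy-4α-hydroxy-1,1-dimethoxy-8α-(triethylsilyloxy)-5αH-eudesm-11(13)-en-12-oate F3. Pyridinium p-toluenesulfonate in acetone/H2O would then remove the silyl ether and the ketal together. The fallback rejoins the route at 18, before step 13.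

3. Step 10. Acylation of the hindered 6α-hydroxyl may be slow, and forcing it may isomerise the angeloyl group from Z to E or bring about translactonisation. The fallback builds the Z-alkene on the substrate instead of transferring it. It sets out from 14: esterification with 2-[bis(2,2,2-trifluoroethoxy)phosphoryl]propanoic acid (DCC, DMAP, CH2Cl2) would give 6α-{2-[bis(2,2,2-trifluoroethoxy)phosphoryl]propanoyloxy}-4α-hydroxy-1,1-dimethoxy-5αH-eudesm-11(13)-en-12,8α-olide F4. A Z-selective Still–Gennari olefination with acetaldehyde (KHMDS, 18-crown-6, THF, −78 °C) would then give the angelate. The fallback rejoins the route at 15.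

**Further compounds**

F0 | step 7 | none | none
F1 | step 12 | methyl 4α,6α,8α-trihydroxy-1,1-dimethoxy-5αH-eudesm-11(13)-en-12-oate | C=C(C(=O)OC)[C@H]1[C@H](O)[C@@H]2[C@@](C)(C[C@@H]1O)C(OC)(OC)CC[C@@]2(C)O
F2 | step 12 | methyl 4α,6α-dihydroxy-1,1-dimethoxy-8α-(triethylsilyloxy)-5αH-eudesm-11(13)-en-12-oate | C=C(C(=O)OC)[C@H]1[C@H](O)[C@@H]2[C@@](C)(C[C@@H]1O[Si](CC)(CC)CC)C(OC)(OC)CC[C@@]2(C)O
F3 | step 12 | methyl 6α-angeloyloxy-4α-hydroxy-1,1-dimethoxy-8α-(triethylsilyloxy)-5αH-eudesm-11(13)-en-12-oate | C=C(C(=O)OC)[C@H]1[C@H](OC(=O)/C(C)=C\C)[C@@H]2[C@@](C)(C[C@@H]1O[Si](CC)(CC)CC)C(OC)(OC)CC[C@@]2(C)O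
F4 | step 10 | 6α-{2-[bis(2,2,2-trifluoroethoxy)phosphoryl]propanoyloxy}-4α-hydroxy-1,1-dimethoxy-5αH-eudesm-11(13)-en-12,8α-olide (both epimers at the phosphonate-bearing carbon) | C=C(C3=O)[C@H]1[C@H](OC(=O)C(C)P(=O)(OCC(F)(F)F)OCC(F)(F)F)[C@@H]2[C@@](C)(C[C@@H]1O3)C(OC)(OC)CC[C@@]2(C)O
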